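## The problem

Erypoegin F (21) is a 2-arylbenzofuran-3-carbaldehyde: a benzofuran (O1, C2, C3, C3a, C4–C7, C7a) with a 2,4-dihydroxyphenyl ring (ring C) at C2, a formyl group at C3, a methoxy group at C6 and a 3-methylbut-2-enyl (prenyl) group at C7. It has no stereocentre and no stereogenic double bond, so nothing in it can or must control anything else in space; the difficulty is purely one of position. The benzo ring is 1,2,3,4-tetrasubstituted (C3a, C7a–O1, C7–prenyl, C6–OMe) and the prenyl group sits between two oxygen-bearing carbons, a pattern that electrophilic prenylation of a 6-oxygenated benzofuran would not deliver cleanly, because C5 and the oxygen compete with C7. The formyl group has to enter C3 although C5 of the benzofuran and C5' of ring C are electron-rich as well. The trisubstituted alkene of the prenyl group does not tolerate strong protic or Lewis acids or halogen electrophiles, the free resorcinol is easily oxidised and attacked by electrophiles, and the aldehyde lies next to the 2'-hydroxyl; late steps must therefore be mild and the phenols are best unmasked under base. The feature that opens the route is the string O1–C7a–C7–C6(–O): it is the skeleton of a 2-furylacetic ester, with C7a as furan C2, C7 as the ester α-carbon carrying the prenyl group and C6 as the ester carbon carrying the methoxy oxygen. A vinyl group on the neighbouring furan carbon supplies C4 and C5, and once the ester is enolised the six carbons C5=C4–C3a=C7a–C7=C6 form a hexatriene in which only the C5–C6 bond is missing.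

## Retrosynthesis

**21 to 20.** The two phenolic O–H bonds are masked as acetates, giving diacetate 20. Acetates are preferred to acetal-type ethers for three reasons. They come off by base-catalysed methanolysis, which touches neither the prenyl alkene nor the aldehyde. They lower the nucleophilicity of ring C for the formylation. And the 2'-substituent cannot cyclise onto C3 under Lewis-acidic conditions. The forward step only has to be a clean transesterification.

**20 to 18.** The C3–CHO bond is cut. Carrying this carbon from the furan stage would place an aldehyde or its surrogate beside the vinyl terminus of the triene and expose it to two enolate steps. Introducing it last uses the natural reactivity of a 2-arylbenzofuran, whose C3 is the β-carbon of a cyclic enol ether. The precursor 18 is simpler by one functional group. The forward reaction must select C3 over C5 and ring C and must spare the alkene.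

**18 to 13 and 15.** The biaryl bond C2–C1' is cut, giving benzofuran 13 and bromide 15, which is the diacetate of 14. Attaching ring C after the benzo ring is built keeps the early enolate chemistry free of aryl esters and makes the route convergent. The cut is feasible because C2–H is the most acidic proton of 13, so that carbon can be metalated selectively. The forward reaction needs an organometallic that tolerates aryl acetates, which points to zinc.

**13 to 11.** This is the central cut: the C5–C6 bond of the benzo ring, which leads back through the ring-closed intermediate 12 to the silyl ketene acetal 11. Closing C4–C5 by an aldol reaction or C3a–C4 by a Friedel–Crafts reaction would each require a precursor with an extra carbonyl group and would deliver C6 as a free phenol. Cutting C5–C6 leaves a triene in which every substituent of the benzo ring is already fixed by connectivity and the C6 oxygen is already methylated. The precursor is an acyclic ester derivative of a simple furan. The forward step must achieve a thermal ring closure that dearomatises the furan for a moment and then lose the silyloxy group rather than the methoxy group.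

**11 to 9 to 8.** The O–Si bond is cut (enolate silylation of ester 9), then the bond between furan C3 and the vinyl group (cross-coupling of bromide 8). The vinyl group follows the ester side chain because the C2 bromide of 5 is the one that reacts first with palladium. Both steps are standard and add nothing that needs control.

**8 to 4 and 5.** The bond between furan C2 and the ester α-carbon is cut, giving ester 4 and dibromide 5. Arylating the already prenylated ester sets C7 with its substituent in one bond formation. The neighbouring option, arylation of an acetate followed by C-prenylation, costs a step and is kept in reserve. The forward reaction needs site selectivity for C2 of 5 and an enolate that does not self-condense.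

**4 to 1 and 2.** The C2–C3 bond of the hexenoate is cut by an orthoester Claisen transform, which leads to alcohol 1 and orthoester 2. It delivers the trisubstituted alkene and the methyl ester, whose methoxy group ends as the C6 methoxy group of 21, from two bulk chemicals in one step.

## Roads not taken

**Alternative 1:** The furan ring is closed last on a finished benzene by cutting C3–C3a and O1–C7a. This leads to the bromo-iodoarene A2, 2-bromo-1-iodo-4-methoxy-3-(3-methylbut-2-enyl)benzene, and the β-keto ester A3, ethyl 3-[2,4-bis(methoxymethoxy)phenyl]-3-oxopropanoate. In the forward direction monovalent copper couples the α-carbon of A3 with the C–I bond of A2 and then the enol oxygen with the neighbouring C–Br bond, giving the benzofuran-3-carboxylate A1 in one operation.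

- Merits: the road is convergent, and the aryl group at C2 and the carbon at C3 arrive together in defined positions. No electrophilic substitution at C3 is needed, and in this respect it is better than the chosen plan, whose formylation depends on relative nucleophilicities.
- Weak points: A2 is a benzene with four different adjacent substituents, so the regiochemical problem of 21 is not solved but moved into a starting material that would itself need several steps. The C–O closure must occur at a bromide flanked on both sides, by the new aryl–carbon bond and by the prenyl group. The ester of A1 has to be reduced and re-oxidised to reach the aldehyde. The acetal protecting groups call for acid at the end, in the presence of the prenyl group.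
- Comparison: against the secure C3 of A1 the chosen plan sets a benzo-ring pattern that comes from an ester without any aromatic substitution, an aldehyde reached at its own oxidation level and base-labile protection.

**Alternative 2:** The benzo ring is again built onto a furan, but at the C4–C5 bond. The precursor is the keto aldehyde A5, 5-[2,4-bis(methoxymethoxy)phenyl]-2-(6-methyl-2-oxohept-5-en-3-yl)furan-3-carbaldehyde. Base forms the methyl ketone enolate, which adds to the formyl carbon; loss of water and enolisation of the ring ketone give the phenol A4.

- Merits: intramolecular aldol condensation with aromatisation is among the most reliable ring closures, it runs under mild conditions, and ring C is present from the start, so no late coupling is needed. In the certainty of its ring-forming step this road is clearly ahead of the chosen one.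
- Weak points: A5 is a 2,3,5-trisubstituted furan whose α-branched ketone side chain must be assembled next to a formyl group that needs protection meanwhile. The more acidic α-position of the ketone is the methine beside the furan, which is unproductive, so the closure relies on reversibility. C6 emerges as a free phenol and needs a methylation. The C3 formylation is still to come, now on a substrate whose ring C carries two donating acetal ethers, so that C5' competes and the 2'-acetal can close onto C3. The final deprotection is acidic.
- Comparison: the chosen plan is shorter, because the C6 oxygen arrives already methylated and the triene is reached in four steps from commercial materials. It pays for this with a ring closure that has no direct precedent.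

**Alternative 3:** The formyl group is viewed as a reduced lactone. The C3–C(=O) bond and the lactone C–O bond of the coumestan A6 are cut back to the benzofuran-3-yl triflate A7, 2-(2,4-dihydroxyphenyl)-6-methoxy-7-(3-methylbut-2-enyl)benzofuran-3-yl trifluoromethanesulfonate. Zerovalent palladium inserts into the C3–O bond of the triflate, carbonylation follows, and the 2'-hydroxyl captures the acylpalladium to close the pyranone ring. Partial hydride reduction of A6 to the lactol would then give 21 as its open hydroxy-aldehyde form.

- Merits: the C3 carbon is placed without any regiochemical question, and the 2'-phenol, a liability elsewhere, serves as the internal nucleophile. This is better than the chosen plan in the security of C3.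
- Weak points: A7 presupposes a 2-arylbenzofuran-3(2H)-one that already carries the 6-methoxy-7-prenyl pattern, so the main problem of 21 is left untouched. Triflation of the enol oxygen beside two free phenols is not realistic without protecting-group steps. Stopping the reduction of an aryl lactone at the lactol is delicate, and over-reduction would force a re-oxidation next to a free resorcinol.
- Comparison: the chosen plan answers the benzo-ring question that this road leaves open and reaches the aldehyde in one step. Against the advantage of A6 it sets the acetates on ring C, which are meant to leave C3 as the only reactive site.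

Key step: step 5

Assumption: ketene acetal 11 is drawn as its (E) isomer (furan cis to OMe); the geometry of this double bond need not be uniform, since either isomer closes to the same racemic 12 and C6 becomes sp2 in 13.

## Route

Step 1
Reactants: 1 2-methylbut-3-en-2-ol; 2 trimethyl orthoacetate
Product: 4 methyl 5-methylhex-4-enoate, via ketene acetal 3 (not isolated)
Conditions: EtCO2H (cat.), excess 2, 110 → 140 °C, MeOH distilled off
Reagents that add atoms: none
Why: Johnson–Claisen (orthoester Claisen) rearrangement: acid-catalysed exchange and loss of methanol give ketene acetal 3, whose [3,3] shift forms the C2–C3 bond and moves the alkene into the trisubstituted position; no stereocentre arises.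

Step 2
Reactants: 4 methyl 5-methylhex-4-enoate; 5 2,3-dibromofuran
Product: 8 methyl 2-(3-bromofuran-2-yl)-5-methylhex-4-enoate (racemic), via lithium enolate 6 (not isolated), via chlorozinc enolate 7 (not isolated)
Conditions: LiN(i-Pr)2, THF, −78 °C; ZnCl2, −78 °C → rt; then 5, Pd(dba)2 (cat.), P(t-Bu)3 (cat.), rt
Reagents that add atoms: none
Why: Palladium-catalysed α-arylation of an ester zinc enolate (Negishi-type coupling of a Reformatsky reagent): zerovalent palladium inserts first into the C2–Br bond of 5, the position next to oxygen that reacts first in cross-couplings of this dibromide, and the zinc enolate avoids Claisen self-condensation of the methyl ester and leaves the C3 bromide in place. The α-stereocentre is formed racemic and is erased in step 4.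

Step 3
Reactants: 8 methyl 2-(3-bromofuran-2-yl)-5-methylhex-4-enoate
Product: 9 methyl 2-(3-ethenylfuran-2-yl)-5-methylhex-4-enoate (racemic)
Conditions: vinylboronic acid pinacol ester, Pd(OAc)2 (cat.), SPhos (cat.), K3PO4, PhMe/H2O, 80 °C
Reagents that add atoms: vinylboronic acid pinacol ester, C=CB1OC(C)(C)C(C)(C)O1
Why: Suzuki–Miyaura coupling of the remaining 3-bromofuran; an electron-rich dialkylbiarylphosphine helps oxidative addition beside the branched substituent, and the phosphate base in a two-phase medium leaves the methyl ester intact.

Step 4
Reactants: 9 methyl 2-(3-ethenylfuran-2-yl)-5-methylhex-4-enoate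
Product: 11 tert-butyl{[(1E)-1-methoxy-5-methyl-2-(3-ethenylfuran-2-yl)hexa-1,4-dien-1-yl]oxy}dimethylsilane, via lithium enolate 10 (not isolated)
Conditions: LiN(i-Pr)2, THF, −78 °C; t-BuMe2SiCl, DMPU, −78 → 0 °C; pentane extraction, used crude
Reagents that add atoms: tert-butyldimethylsilyl chloride, CC(C)(C)[Si](C)(C)Cl
Why: Kinetic deprotonation of the α-furyl ester and O-silylation of the enolate in the presence of a polar cosolvent, as in the first stage of an Ireland–Claisen rearrangement; the fully substituted α-carbon disfavours C-silylation and the tert-butyldimethylsilyl group gives a ketene acetal that survives extraction and heating.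

Step 5
Reactants: 11 tert-butyl{[(1E)-1-methoxy-5-methyl-2-(3-ethenylfuran-2-yl)hexa-1,4-dien-1-yl]oxy}dimethylsilane
Product: 13 6-methoxy-7-(3-methylbut-2-enyl)benzofuran, via dihydrobenzofuran 12 (not isolated)
Conditions: PhMe (degassed, dilute), i-Pr2NEt (cat.), base-washed sealed tube, 160 °C
Reagents that add atoms: none
Why: Proposed new method: heating brings the s-cis,s-cis conformer of triene 11 (C5=C4–C3a=C7a–C7=C6, its central double bond being the furan C2=C3 bond, held cis by the ring) to a thermal, suprafacial disrotatory 6π electrocyclization that forms the C5–C6 bond and closes the six-membered carbocycle of 12, in which the furan is dearomatised for the moment. 12 then loses tert-butyldimethylsilanol, either directly across C5–C6 or across C6–C7 after a suprafacial 1,5-hydrogen shift from C5 to C7 has restored the furan, and the gain of a benzene ring and the furan pulls the reversible, uphill closure forward. The closest known reaction types are the thermal electrocyclization–aromatisation of 2,3-dialkenyl furans and indoles (carbazoles from 2,3-divinylindoles), the closure of dienylketenes to phenols, and the eliminative aromatisation of ketene acetal adducts. No stereocentre is left: C6 of 12 forms racemic and becomes sp2, and both geometric isomers of 11 give the same 12. Regiochemistry needs no control, because the place of every substituent follows from the connectivity of the triene. The selectivity the step needs is loss of the silyloxy and not the methoxy group: in an aprotic, amine-buffered medium with no acid to protonate the more basic methoxy oxygen, the silanolate is the better nucleofuge and the methoxy group the better donor to the developing cyclohexadienyl cation, while the fully substituted C7 blocks O-to-C silyl migration.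

Step 6
Reactants: 14 4-bromobenzene-1,3-diol (4-bromoresorcinol)
Product: 15 4-bromo-1,3-phenylene diacetate
Conditions: Ac2O, pyridine, DMAP (cat.), CH2Cl2, 0 °C → rt
Reagents that add atoms: acetic anhydride, CC(=O)OC(C)=O
Why: Nucleophile-catalysed O-acylation of both phenols; the acetates tolerate the organozinc coupling, lower the nucleophilicity of ring C for step 8 and come off under mild base at the end.

Step 7
Reactants: 13 6-methoxy-7-(3-methylbut-2-enyl)benzofuran; 15 4-bromo-1,3-phenylene diacetate
Product: 18 4-[6-methoxy-7-(3-methylbut-2-enyl)benzofuran-2-yl]-1,3-phenylene diacetate, via 2-lithiobenzofuran 16 (not isolated), via benzofuran-2-ylzinc chloride 17 (not isolated)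
Conditions: n-BuLi, THF, −78 °C; ZnCl2, −78 °C → rt; then 15, Pd2(dba)3 (cat.), XPhos (cat.), THF, 50 °C
Reagents that add atoms: none
Why: C2–H, the most acidic proton of a benzofuran, is removed by n-BuLi at low temperature; transmetalation gives an arylzinc chloride that does not attack aryl acetates and undergoes Negishi coupling with the ortho-substituted bromide under a bulky biarylphosphine–palladium catalyst.

Step 8
Reactants: 18 4-[6-methoxy-7-(3-methylbut-2-enyl)benzofuran-2-yl]-1,3-phenylene diacetate
Product: 20 4-[3-formyl-6-methoxy-7-(3-methylbut-2-enyl)benzofuran-2-yl]-1,3-phenylene diacetate, via iminium salt 19 (not isolated)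
Conditions: POCl3, DMF, 0 → 50 °C; then aq. NaOAc, rt
Reagents that add atoms: N,N-dimethylformamide, CN(C)C=O; water, O
Why: Vilsmeier–Haack formylation: C3 is the β-carbon of the cyclic enol ether O1–C2=C3 and attack there gives a cation at C2 stabilised by O1 and the aryl group, whereas ring C is deactivated by its acetates and C5 has only aryl-ether activation; buffered hydrolysis of iminium salt 19 frees the aldehyde without exposing the prenyl group to strong acid.

Step 9
Reactants: 20 4-[3-formyl-6-methoxy-7-(3-methylbut-2-enyl)benzofuran-2-yl]-1,3-phenylene diacetate
Product: 21 2-(2,4-dihydroxyphenyl)-6-methoxy-7-(3-methylbut-2-enyl)benzofuran-3-carbaldehyde (erypoegin F)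
Conditions: K2CO3 (cat.), MeOH, 0 °C → rt
Reagents that add atoms: none
Why: Base-catalysed transesterification (methanolysis) of the two aryl acetates, much faster than any reaction of the non-enolisable aldehyde, the methyl ether or the alkene; it releases 21.

## Compound list

1 | 2-methylbut-3-en-2-ol | C=CC(C)(C)O | starting material
2 | trimethyl orthoacetate | COC(C)(OC)OC | starting material
3 | 2-[(1-methoxyethenyl)oxy]-2-methylbut-3-ene | C=C(OC)OC(C)(C)C=C | intermediate (not isolated)
4 | methyl 5-methylhex-4-enoate | COC(=O)CCC=C(C)C | intermediate
5 | 2,3-dibromofuran | Brc1ccoc1Br | starting material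
6 | lithium 1-methoxy-5-methylhexa-1,4-dien-1-olate | COC(O[Li])=CCC=C(C)C | intermediate (not isolated)
7 | chloro(1-methoxy-5-methyl-1-oxohex-4-en-2-yl)zinc (zinc enolate, drawn C-bound) | COC(=O)C([Zn]Cl)CCC=C(C)C | intermediate (not isolated)
8 | methyl 2-(3-bromofuran-2-yl)-5-methylhex-4-enoate (racemic) | COC(=O)C(CC=C(C)C)c1occc1Br | intermediate
9 | methyl 2-(3-ethenylfuran-2-yl)-5-methylhex-4-enoate (racemic) | COC(=O)C(CC=C(C)C)c1occc1C=C | intermediate
10 | lithium 1-methoxy-5-methyl-2-(3-ethenylfuran-2-yl)hexa-1,4-dien-1-olate | COC(O[Li])=C(CC=C(C)C)c1occc1C=C | intermediate (not isolated)
11 | tert-butyl{[(1E)-1-methoxy-5-methyl-2-(3-ethenylfuran-2-yl)hexa-1,4-dien-1-yl]oxy}dimethylsilane | C=Cc1ccoc1/C(CC=C(C)C)=C(\OC)O[Si](C)(C)C(C)(C)C | intermediate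
12 | 6-[tert-butyl(dimethyl)silyloxy]-6-methoxy-7-(3-methylbut-2-enyl)-5,6-dihydrobenzofuran (racemic) | COC1(O[Si](C)(C)C(C)(C)C)CC=C2C=COC2=C1CC=C(C)C | intermediate (not isolated)
13 | 6-methoxy-7-(3-methylbut-2-enyl)benzofuran | COc1ccc2ccoc2c1CC=C(C)C | intermediate
14 | 4-bromobenzene-1,3-diol (4-bromoresorcinol) | Oc1ccc(Br)c(O)c1 | starting material
15 | 4-bromo-1,3-phenylene diacetate | CC(=O)Oc1ccc(Br)c(OC(C)=O)c1 | intermediate
16 | [6-methoxy-7-(3-methylbut-2-enyl)benzofuran-2-yl]lithium | [Li]c1cc2ccc(OC)c(CC=C(C)C)c2o1 | intermediate (not isolated)
17 | chloro[6-methoxy-7-(3-methylbut-2-enyl)benzofuran-2-yl]zinc | Cl[Zn]c1cc2ccc(OC)c(CC=C(C)C)c2o1 | intermediate (not isolated)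
18 | 4-[6-methoxy-7-(3-methylbut-2-enyl)benzofuran-2-yl]-1,3-phenylene diacetate | COc1ccc2cc(-c3ccc(OC(C)=O)cc3OC(C)=O)oc2c1CC=C(C)C | intermediate
19 | N-{[2-(2,4-diacetoxyphenyl)-6-methoxy-7-(3-methylbut-2-enyl)benzofuran-3-yl]methylidene}-N-methylmethanaminium chloride | C[N+](C)=Cc1c(-c2ccc(OC(C)=O)cc2OC(C)=O)oc2c(CC=C(C)C)c(OC)ccc12.[Cl-] | intermediate (not isolated)
20 | 4-[3-formyl-6-methoxy-7-(3-methylbut-2-enyl)benzofuran-2-yl]-1,3-phenylene diacetate | COc1ccc2c(C=O)c(-c3ccc(OC(C)=O)cc3OC(C)=O)oc2c1CC=C(C)C | intermediate
21 | 2-(2,4-dihydroxyphenyl)-6-methoxy-7-(3-methylbut-2-enyl)benzofuran-3-carbaldehyde (erypoegin F) | COc1ccc2c(C=O)c(-c3ccc(O)cc3O)oc2c1CC=C(C)C | target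

## Step count and least certain steps

Total: 9 steps. Longest linear sequence: 8 steps (steps 1–5 and 7–9); step 6 is a one-step side branch.

**Step 5 (key step, proposed new method).**
- Risk: the closure may be too slow at temperatures the ketene acetal survives, because one oxygen substituent must turn inward at the C6 terminus and the closed form is dearomatised; hydrolysis, silyl transfer or oligomerisation of the vinylfuran would then win. The second risk is loss of methanol in place of silanol if traces of acid are present.
- Fallback: it sets out from 9 and returns at 13, using the known closure of dienylketenes. Saponification of 9 (LiOH, THF/H2O) gives 5-methyl-2-(3-ethenylfuran-2-yl)hex-4-enoic acid F1. Oxalyl chloride with catalytic DMF in CH2Cl2 gives 5-methyl-2-(3-ethenylfuran-2-yl)hex-4-enoyl chloride F2. Et3N in hot toluene removes HCl to give 5-methyl-2-(3-ethenylfuran-2-yl)hexa-1,4-dien-1-one F3, a dienylketene. F3 closes by the 6π electrocyclization that is the ring-forming event of the Danheiser and Dötz benzannulations, and tautomerises to 7-(3-methylbut-2-enyl)benzofuran-6-ol F4. O-Methylation (MeI, K2CO3, acetone) gives 13.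
- If methanol is lost in part in the main step, desilylation and the same O-methylation of the crude product would converge the mixture on 13.

**Step 2.**
- Risk: slow transmetalation and reductive elimination of the α-branched zinc enolate beside the C3 bromide, which would allow a second oxidative addition at C3–Br or reduction of the C–Br bonds.
- Fallback: it sets out from 5 and returns at 8, and changes the order of bond formation. The unbranched Reformatsky reagent BrZnCH2CO2Me (from methyl bromoacetate and zinc) is coupled with 5 at C2 under Pd(dba)2/P(t-Bu)3 to give methyl 2-(3-bromofuran-2-yl)acetate F5. The enolate of F5 (LiN(SiMe3)2, THF, −78 °C) is alkylated with 1-bromo-3-methylbut-2-ene to give 8. Ester 4 is then not needed.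

**Step 8.**
- Risk: attack of the chloroiminium ion or of liberated HCl on the prenyl alkene, competing formylation at C5, or slow reaction because the twisted diacetoxyphenyl ring donates little to C2.
- Fallback: it sets out from 18 and returns at 20, replacing electrophilic acylation by halogenation and carbonylation. Iodination with N-iodosuccinimide (MeCN, 0 °C) gives 4-[3-iodo-6-methoxy-7-(3-methylbut-2-enyl)benzofuran-2-yl]-1,3-phenylene diacetate F6. Palladium-catalysed reductive carbonylation (Pd(OAc)2, 1,3-bis(diphenylphosphino)propane, CO, Et3SiH, Na2CO3, DMF, 80 °C) turns the C–I bond into the formyl group of 20.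

**Step 7.**
- Risk: incomplete or unselective metalation (competition from the benzylic–allylic CH2 of the prenyl group), or acyl transfer from the acetates to residual organolithium.
- Fallback: it sets out from 13 and 15 and returns at 18 without any organometallic reagent, by direct C2–H arylation of the benzofuran (Pd(OAc)2, KOAc, DMA, 130 °C). It makes no new compound.

## Further compounds

F1 | step 5 | 5-methyl-2-(3-ethenylfuran-2-yl)hex-4-enoic acid (racemic) | OC(=O)C(CC=C(C)C)c1occc1C=C
F2 | step 5 | 5-methyl-2-(3-ethenylfuran-2-yl)hex-4-enoyl chloride (racemic) | ClC(=O)C(CC=C(C)C)c1occc1C=C
F3 | step 5 | 5-methyl-2-(3-ethenylfuran-2-yl)hexa-1,4-dien-1-one | O=C=C(CC=C(C)C)c1occc1C=C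
F4 | step 5 | 7-(3-methylbut-2-enyl)benzofuran-6-ol | Oc1ccc2ccoc2c1CC=C(C)C
F5 | step 2 | methyl 2-(3-bromofuran-2-yl)acetate | COC(=O)Cc1occc1Br
F6 | step 8 | 4-[3-iodo-6-methoxy-7-(3-methylbut-2-enyl)benzofuran-2-yl]-1,3-phenylene diacetate | COc1ccc2c(I)c(-c3ccc(OC(C)=O)cc3OC(C)=O)oc2c1CC=C(C)C
F0 | step 7 | none | none
A1 | alternative 1 | ethyl 2-[2,4-bis(methoxymethoxy)phenyl]-6-methoxy-7-(3-methylbut-2-enyl)benzofuran-3-carboxylate | CCOC(=O)c1c(-c2ccc(OCOC)cc2OCOC)oc2c(CC=C(C)C)c(OC)ccc12
A2 | alternative 1 | 2-bromo-1-iodo-4-methoxy-3-(3-methylbut-2-enyl)benzene | COc1ccc(I)c(Br)c1CC=C(C)C
A3 | alternative 1 | ethyl 3-[2,4-bis(methoxymethoxy)phenyl]-3-oxopropanoate | CCOC(=O)CC(=O)c1ccc(OCOC)cc1OCOC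
A4 | alternative 2 | 2-[2,4-bis(methoxymethoxy)phenyl]-7-(3-methylbut-2-enyl)benzofuran-6-ol | COCOc1ccc(-c2cc3ccc(O)c(CC=C(C)C)c3o2)c(OCOC)c1
A5 | alternative 2 | 5-[2,4-bis(methoxymethoxy)phenyl]-2-(6-methyl-2-oxohept-5-en-3-yl)furan-3-carbaldehyde (racemic) | CC(=O)C(CC=C(C)C)c1oc(-c2ccc(OCOC)cc2OCOC)cc1C=O
A6 | alternative 3 | 3-hydroxy-9-methoxy-10-(3-methylbut-2-enyl)coumestan | COc1ccc2c(c1CC=C(C)C)oc1-c3ccc(O)cc3OC(=O)c12
A7 | alternative 3 | 2-(2,4-dihydroxyphenyl)-6-methoxy-7-(3-methylbut-2-enyl)benzofuran-3-yl trifluoromethanesulfonate | COc1ccc2c(OS(=O)(=O)C(F)(F)F)c(-c3ccc(O)cc3O)oc2c1CC=C(C)C
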